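Everything rests on cutting ring A at C6–C7, C4a–C5 and C7–C8, which leaves a pyran-fused 3-alkoxycyclobutenone and a prenylated methoxyalkyne. One thermal operation (four-electron opening, ketene–alkyne [2+2], second opening, six-electron closure, tautomerisation) builds the whole benzene ring. It exploits the contiguous pattern of ring A, C8a–O1, C4a–C4, C5–OMe, C6–prenyl, C7–OH and C8–H, so that prenylation at C6 rather than C8 never depends on electrophilic substitution. The precursor is a (4R)-4-aryl-2-oxabicyclo[4.2.0]oct-1(6)-en-7-one that already carries ring C, the C3 stereocentre from an auxiliary-controlled Michael addition, and the silyl-protected chromene ring B.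

Key step: step 15

Remark 1: the stereocentre of the target SMILES is read as (3R). Isoflavan numbering (O1, C2, C3, C4, C4a, C5 to C8, C8a; ring A benzene, ring C pyran, ring B the aryl group on C3) is used for every atom that ends up in the target.
Remark 2: Ar = 2,2-dimethyl-5-(triisopropylsilyloxy)-2H-chromen-8-yl. The ring B phenol is carried as the triisopropylsilyl ether because a smaller silyl ether para to a formyl group would be at risk in step 2. This choice also leaves the alkyl tert-butyldimethylsilyl ether of 20 to 24 selectively removable by acid.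
Remark 3: the C5 methoxy group must come from a methyl ynol ether, so 30 is made from chloroacetaldehyde dimethyl acetal. Ethoxyacetylene serves only to build the four-membered ring, where its ethoxy group is lost again.

Step 1
Reactants: 1 2,4-dihydroxybenzaldehyde
Product: 2 2-hydroxy-4-(triisopropylsilyloxy)benzaldehyde
Conditions: iPr3SiCl (1.05 equiv), imidazole, CH2Cl2, 0 °C to rt
Reagents that add atoms: triisopropylsilyl chloride, CC(C)[Si](Cl)(C(C)C)C(C)C
Why: Chemoselective O-silylation, in which the C2 hydroxyl is tied up in a hydrogen bond to the formyl group so that the bulky silyl chloride should take only the free C4 hydroxyl.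

Step 2
Reactants: 2 2-hydroxy-4-(triisopropylsilyloxy)benzaldehyde; 3 3-chloro-3-methylbut-1-yne
Product: 4 2-[(2-methylbut-3-yn-2-yl)oxy]-4-(triisopropylsilyloxy)benzaldehyde
Conditions: DBU, CuCl2·2H2O (1 mol %), MeCN, 0 °C
Reagents that add atoms: none
Why: Copper-catalysed O-propargylation of a phenol with a tertiary propargylic chloride, which runs at 0 °C even on hindered and electron-poor phenols and so avoids the hot carbonate conditions that strip aryl silyl ethers.

Step 3
Reactants: 4 2-[(2-methylbut-3-yn-2-yl)oxy]-4-(triisopropylsilyloxy)benzaldehyde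
Product: 7 2,2-dimethyl-5-(triisopropylsilyloxy)-2H-chromene-8-carbaldehyde (ArCHO), via allenylphenol 5 (not isolated), via o-quinone methide 6 (not isolated)
Conditions: xylenes, 140 °C
Reagents that add atoms: none
Why: Aromatic propargyl Claisen rearrangement to the only free ortho position, tautomerisation to 5, 1,5-hydrogen shift to 6 and oxa-six-electron electrocyclisation, the standard thermal route from aryl 1,1-dimethylpropargyl ethers to 2,2-dimethyl-2H-chromenes, here forced to use the oxygen next to the formyl group as ring B requires.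

Step 4
Reactants: 7 ArCHO; 8 (methoxymethyl)triphenylphosphonium chloride
Product: 10 8-(2-methoxyethenyl)-2,2-dimethyl-5-(triisopropylsilyloxy)-2H-chromene (E/Z mixture), via ylide 9 (not isolated)
Conditions: KOtBu, THF, 0 °C, then 7, 0 °C to rt
Reagents that add atoms: none
Why: Wittig methoxymethylenation of a non-enolisable aromatic aldehyde, which adds the carbon that becomes C2, the alkene geometry being irrelevant for the next step.

Step 5
Reactants: 10 8-(2-methoxyethenyl)-2,2-dimethyl-5-(triisopropylsilyloxy)-2H-chromene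
Product: 11 2-Ar-acetaldehyde
Conditions: 2 M aq HCl, THF, 40 °C
Reagents that add atoms: water, O
Why: Acid hydrolysis of an enol ether through the oxocarbenium ion, fast for an electron-rich styryl ether under dilute acid that the chromene and the aryl triisopropylsilyl ether should tolerate.

Step 6
Reactants: 11 2-Ar-acetaldehyde
Product: 12 2-Ar-acetic acid
Conditions: NaClO2, NaH2PO4, 2-methylbut-2-ene, t-BuOH/H2O, 0 °C to rt
Reagents that add atoms: sodium chlorite, [Na+].[O-]Cl=O
Why: Pinnick oxidation, which takes the sensitive arylacetaldehyde to the acid at buffered pH while the alkene scavenger intercepts hypochlorous acid before it can reach the chromene double bond.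

Step 7
Reactants: 12 2-Ar-acetic acid; 13 (4R)-4-benzyl-1,3-oxazolidin-2-one
Product: 15 (4R)-4-benzyl-3-(2-Ar-acetyl)-1,3-oxazolidin-2-one, via mixed anhydride 14 (not isolated)
Conditions: t-BuCOCl, Et3N, THF, −20 °C, then LiCl, 13, −20 °C to rt
Reagents that add atoms: pivaloyl chloride, CC(C)(C)C(=O)Cl (atoms in intermediate 14 only)
Why: N-acylation of an oxazolidinone through the mixed pivalic anhydride with LiCl activation, in which the auxiliary attacks the less hindered arylacetyl carbonyl and no strong base is needed.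

Step 8
Reactants: 15 (4R)-4-benzyl-3-(2-Ar-acetyl)-1,3-oxazolidin-2-one; 16 tert-butyl acrylate
Product: 18 tert-butyl (4R)-5-[(4R)-4-benzyl-2-oxo-1,3-oxazolidin-3-yl]-4-Ar-5-oxopentanoate, via titanium enolate 17 (not isolated)
Conditions: TiCl4/Ti(OiPr)4 (3:1, gives TiCl3(OiPr)), iPr2NEt, CH2Cl2, 0 °C, then 16, 0 °C
Reagents that add atoms: trichloro(isopropoxy)titanium, CC(C)O[Ti](Cl)(Cl)Cl (atoms in intermediate 17 only)
Why: Auxiliary-controlled Michael addition of a chlorotitanium imide enolate to an acrylate, in which soft enolisation gives the chelated (Z)-enolate 17, the benzyl group of the (4R)-auxiliary shields one face and the acrylate adds to the other, which sets C3 as (R) in the same sense as enolate alkylations of such imides, while chelation of the titanium by the imide keeps the Lewis acid away from the chromene.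

Step 9
Reactants: 18 tert-butyl (4R)-5-[(4R)-4-benzyl-2-oxo-1,3-oxazolidin-3-yl]-4-Ar-5-oxopentanoate
Product: 19 tert-butyl (4R)-4-Ar-5-hydroxypentanoate
Conditions: LiBH4, H2O (1 equiv), Et2O/THF, 0 °C
Reagents that add atoms: none
Why: Reductive removal of the auxiliary, in which LiBH4 attacks the activated exocyclic imide carbonyl much faster than the hindered tert-butyl ester and the medium is too weakly basic to epimerise the benzylic C3 centre.

Step 10
Reactants: 19 tert-butyl (4R)-4-Ar-5-hydroxypentanoate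
Product: 20 tert-butyldimethylsilyl (4R)-4-Ar-5-(tert-butyldimethylsilyloxy)pentanoate
Conditions: TBSOTf (2.5 equiv), 2,6-lutidine, CH2Cl2, 0 °C to rt
Reagents that add atoms: tert-butyldimethylsilyl triflate, CC(C)(C)[Si](C)(C)OS(=O)(=O)C(F)(F)F
Why: Silyl triflate chemistry does two jobs in one flask, O-silylation of the primary alcohol and conversion of the tert-butyl ester into the silyl ester with loss of isobutene, under lutidine buffering that spares the chromene the strong acid otherwise needed for a tert-butyl ester.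

Step 11
Reactants: 20 tert-butyldimethylsilyl (4R)-4-Ar-5-(tert-butyldimethylsilyloxy)pentanoate; 21 ethoxyacetylene
Product: 24 4-[(2R)-2-Ar-3-(tert-butyldimethylsilyloxy)propyl]-3-ethoxycyclobut-2-en-1-one (both epimers at the ring carbon C4), via acid chloride 22 (not isolated), via alkylketene 23 (not isolated)
Conditions: (COCl)2, DMF (cat.), CH2Cl2, 0 °C to rt, concentrate, then slow addition to 21 (5 equiv), Et3N, Et2O, rt
Reagents that add atoms: oxalyl chloride, O=C(Cl)C(=O)Cl (chlorine in intermediate 22 only)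
Why: The silyl ester reacts with the Vilsmeier reagent to give 22 without free HCl, triethylamine dehydrochlorinates it to 23, and the ketene–alkoxyalkyne [2+2] cycloaddition (nucleophilic CH of 21 to the ketene carbonyl carbon) gives the 4-alkyl-3-ethoxycyclobutenone, slow addition and excess alkyne holding back ketene dimerisation.

Step 12
Reactants: 24 4-[(2R)-2-Ar-3-(tert-butyldimethylsilyloxy)propyl]-3-ethoxycyclobut-2-en-1-one
Product: 25 3-hydroxy-2-[(2R)-2-Ar-3-hydroxypropyl]cyclobut-2-en-1-one (enol form of the 2-substituted cyclobutane-1,3-dione)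
Conditions: 1 M aq HCl, THF, rt
Reagents that add atoms: water, O
Why: Acid hydrolysis of a vinylogous ester gives the 2-alkylcyclobutane-1,3-dione, which rests as the more substituted enol, and the same dilute acid cleaves the primary alkyl silyl ether but not the far more acid-stable aryl triisopropylsilyl ether.

Step 13
Reactants: 25 3-hydroxy-2-[(2R)-2-Ar-3-hydroxypropyl]cyclobut-2-en-1-one
Product: 26 (4R)-4-Ar-2-oxabicyclo[4.2.0]oct-1(6)-en-7-one
Conditions: PPh3, DIAD, THF (0.01 M), 0 °C to rt
Reagents that add atoms: none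
Why: Intramolecular Mitsunobu etherification, in which the vinylogous acid (about as acidic as a carboxylic acid) protonates the betaine and its oxygen displaces the activated C2 oxygen in a six-membered closure of ring C, C-alkylation would need a four-membered ring, either enolate oxygen gives the same compound, the alkyl group stays on the enone carbon C4a, and C3 is not touched.

Step 14
Reactants: 27 chloroacetaldehyde dimethyl acetal; 28 prenyl bromide
Product: 30 1-methoxy-5-methylhex-4-en-1-yne, via sodium methoxyacetylide 29 (not isolated)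
Conditions: NaNH2 (3.0 equiv), NH3(l), −33 °C, then 28, −33 °C, H2O/pentane work-up, distillation
Reagents that add atoms: sodium amide, [Na+].[NH2-] (sodium in intermediate 29 only)
Why: Twofold base-induced elimination (methanol and HCl) from the chloroacetal and deprotonation give 29, whose SN2 alkylation by the primary allylic bromide is the standard way to 1-alkoxy-1-alkynes in liquid ammonia.

Step 15
Reactants: 26 (4R)-4-Ar-2-oxabicyclo[4.2.0]oct-1(6)-en-7-one; 30 1-methoxy-5-methylhex-4-en-1-yne
Product: 35 (3R)-3-Ar-5-methoxy-6-(3-methylbut-2-enyl)-3,4-dihydro-2H-chromen-7-ol, via vinylketene 31 (not isolated), via spirocyclobutenone 32 (not isolated), via dienylketene 33 (not isolated), via cyclohexadienone 34 (not isolated)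
Conditions: 30 (2.5 equiv), toluene (0.5 M), base-washed sealed tube, 110 °C, then 145 °C
Reagents that add atoms: none
Why: Heating opens the strained ring-fused cyclobutenone 26 by four-electron electrocyclic cleavage of its C7–C8 bond to the s-cis-locked vinylketene 31, whose electrophilic ketene carbon (future C7) is attacked by the nucleophilic, prenyl-bearing carbon of 30 while the methoxy-bearing carbon bonds to C4a, giving spirocyclobutenone 32 in a [2+2] cycloaddition. A second four-electron opening of 32 gives dienylketene 33, and ring A closes by disrotatory six-electron electrocyclisation (new C7–C8 bond) to cyclohexadienone 34, which tautomerises to the C7 phenol 35. This is a Danheiser benzannulation of a cyclobutenone with a 1-alkoxyalkyne, a reaction type established for 2,3-disubstituted and oxygenated cyclobutenones and for methyl ynol ethers that carry an allylic side chain. No lasting stereocentre is formed (the spiro carbon of 32 becomes aromatic C4a), and the remote C3 centre has no acidic hydrogen and should pass unchanged. The selectivity needed is the orientation of the ketene–alkyne union, and the polarisation of the ynol ether (electron-rich at the carbon beta to oxygen) secures it, so that prenyl ends on C6 between C5–OMe and C7–OH while C8 keeps its hydrogen. A methyl ynol ether cannot suffer the retro-ene loss of alkene that limits ethyl and tert-butyl ynol ethers, the excess of 30 should outcompete acylation of the product phenol by 31, and the neutral medium spares the chromene, the prenyl group and the silyl ether.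

Step 16
Reactants: 35 (3R)-3-Ar-5-methoxy-6-(3-methylbut-2-enyl)-3,4-dihydro-2H-chromen-7-ol
Product: 36 (3R)-3-(5-hydroxy-2,2-dimethyl-2H-chromen-8-yl)-5-methoxy-6-(3-methylbut-2-enyl)-3,4-dihydro-2H-chromen-7-ol (target)
Conditions: Bu4NF, AcOH (1:1), THF, 0 °C
Reagents that add atoms: none
Why: Fluoride-induced cleavage of an aryl silyl ether, driven by the Si–F bond and the phenoxide leaving group, is fast at 0 °C, and the acetic acid buffer keeps both phenols protonated so that the prenyl group, the chromene and C3 are not at risk.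

Compound list
1 | 2,4-dihydroxybenzaldehyde | O=Cc1ccc(O)cc1O | starting material
2 | 2-hydroxy-4-(triisopropylsilyloxy)benzaldehyde | O=Cc1ccc(O[Si](C(C)C)(C(C)C)C(C)C)cc1O | intermediate
3 | 3-chloro-3-methylbut-1-yne | C#CC(C)(C)Cl | starting material
4 | 2-[(2-methylbut-3-yn-2-yl)oxy]-4-(triisopropylsilyloxy)benzaldehyde | O=Cc1ccc(O[Si](C(C)C)(C(C)C)C(C)C)cc1OC(C)(C)C#C | intermediate
5 | 2-hydroxy-3-(3-methylbuta-1,2-dienyl)-4-(triisopropylsilyloxy)benzaldehyde (allenylphenol, not isolated) | O=Cc1ccc(O[Si](C(C)C)(C(C)C)C(C)C)c(C=C=C(C)C)c1O | intermediate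
6 | 5-(3-methylbut-2-enylidene)-6-oxo-4-(triisopropylsilyloxy)cyclohexa-1,3-diene-1-carbaldehyde (o-quinone methide, not isolated) | O=CC1=CC=C(O[Si](C(C)C)(C(C)C)C(C)C)C(=CC=C(C)C)C1=O | intermediate
7 | 2,2-dimethyl-5-(triisopropylsilyloxy)-2H-chromene-8-carbaldehyde | O=Cc1ccc(O[Si](C(C)C)(C(C)C)C(C)C)c2c1OC(C)(C)C=C2 | intermediate
8 | (methoxymethyl)triphenylphosphonium chloride | COC[P+](c1ccccc1)(c1ccccc1)c1ccccc1.[Cl-] | starting material
9 | (methoxymethylidene)triphenylphosphorane (ylide, not isolated) | COC=P(c1ccccc1)(c1ccccc1)c1ccccc1 | intermediate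
10 | 8-(2-methoxyethenyl)-2,2-dimethyl-5-(triisopropylsilyloxy)-2H-chromene, E/Z mixture | COC=Cc1ccc(O[Si](C(C)C)(C(C)C)C(C)C)c2c1OC(C)(C)C=C2 | intermediate
11 | 2-[2,2-dimethyl-5-(triisopropylsilyloxy)-2H-chromen-8-yl]acetaldehyde | O=CCc1ccc(O[Si](C(C)C)(C(C)C)C(C)C)c2c1OC(C)(C)C=C2 | intermediate
12 | 2-[2,2-dimethyl-5-(triisopropylsilyloxy)-2H-chromen-8-yl]acetic acid | O=C(O)Cc1ccc(O[Si](C(C)C)(C(C)C)C(C)C)c2c1OC(C)(C)C=C2 | intermediate
13 | (4R)-4-benzyl-1,3-oxazolidin-2-one | O=C1N[C@H](Cc2ccccc2)CO1 | starting material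
14 | 2-Ar-acetic pivalic anhydride (not isolated) | CC(C)(C)C(=O)OC(=O)Cc1ccc(O[Si](C(C)C)(C(C)C)C(C)C)c2c1OC(C)(C)C=C2 | intermediate
15 | (4R)-4-benzyl-3-(2-Ar-acetyl)-1,3-oxazolidin-2-one | O=C(Cc1ccc(O[Si](C(C)C)(C(C)C)C(C)C)c2c1OC(C)(C)C=C2)N1[C@H](Cc2ccccc2)COC1=O | intermediate
16 | tert-butyl acrylate | C=CC(=O)OC(C)(C)C | starting material
17 | dichloro(isopropoxy)titanium (Z)-enolate of 15 (not isolated) | CC(C)O[Ti](Cl)(Cl)O/C(=C\c1ccc(O[Si](C(C)C)(C(C)C)C(C)C)c2c1OC(C)(C)C=C2)N1[C@H](Cc2ccccc2)COC1=O | intermediate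
18 | tert-butyl (4R)-5-[(4R)-4-benzyl-2-oxo-1,3-oxazolidin-3-yl]-4-Ar-5-oxopentanoate | CC(C)(C)OC(=O)CC[C@H](c1ccc(O[Si](C(C)C)(C(C)C)C(C)C)c2c1OC(C)(C)C=C2)C(=O)N1[C@H](Cc2ccccc2)COC1=O | intermediate
19 | tert-butyl (4R)-4-Ar-5-hydroxypentanoate | CC(C)(C)OC(=O)CC[C@H](c1ccc(O[Si](C(C)C)(C(C)C)C(C)C)c2c1OC(C)(C)C=C2)CO | intermediate
20 | tert-butyldimethylsilyl (4R)-4-Ar-5-(tert-butyldimethylsilyloxy)pentanoate | CC(C)(C)[Si](C)(C)OC(=O)CC[C@H](c1ccc(O[Si](C(C)C)(C(C)C)C(C)C)c2c1OC(C)(C)C=C2)CO[Si](C)(C)C(C)(C)C | intermediate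
21 | ethoxyacetylene | CCOC#C | starting material
22 | (4R)-4-Ar-5-(tert-butyldimethylsilyloxy)pentanoyl chloride (not isolated) | O=C(Cl)CC[C@H](c1ccc(O[Si](C(C)C)(C(C)C)C(C)C)c2c1OC(C)(C)C=C2)CO[Si](C)(C)C(C)(C)C | intermediate
23 | (4R)-4-Ar-5-(tert-butyldimethylsilyloxy)pent-1-en-1-one (alkylketene, not isolated) | O=C=CC[C@H](c1ccc(O[Si](C(C)C)(C(C)C)C(C)C)c2c1OC(C)(C)C=C2)CO[Si](C)(C)C(C)(C)C | intermediate
24 | 4-[(2R)-2-Ar-3-(tert-butyldimethylsilyloxy)propyl]-3-ethoxycyclobut-2-en-1-one, both epimers at ring C4 | CCOC1=CC(=O)C1C[C@H](c1ccc(O[Si](C(C)C)(C(C)C)C(C)C)c2c1OC(C)(C)C=C2)CO[Si](C)(C)C(C)(C)C | intermediate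
25 | 3-hydroxy-2-[(2R)-2-Ar-3-hydroxypropyl]cyclobut-2-en-1-one | O=C1CC(O)=C1C[C@H](c1ccc(O[Si](C(C)C)(C(C)C)C(C)C)c2c1OC(C)(C)C=C2)CO | intermediate
26 | (4R)-4-[2,2-dimethyl-5-(triisopropylsilyloxy)-2H-chromen-8-yl]-2-oxabicyclo[4.2.0]oct-1(6)-en-7-one | O=C1CC2=C1C[C@H](c1ccc(O[Si](C(C)C)(C(C)C)C(C)C)c3c1OC(C)(C)C=C3)CO2 | intermediate
27 | chloroacetaldehyde dimethyl acetal (2-chloro-1,1-dimethoxyethane) | COC(CCl)OC | starting material
28 | prenyl bromide (1-bromo-3-methylbut-2-ene) | CC(C)=CCBr | starting material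
29 | sodium methoxyacetylide (not isolated) | COC#[C-].[Na+] | intermediate
30 | 1-methoxy-5-methylhex-4-en-1-yne | COC#CCC=C(C)C | intermediate
31 | 2-[(5R)-5-Ar-2-methylideneoxan-3-ylidene]ethen-1-one (vinylketene, not isolated) | O=C=C1C[C@H](c2ccc(O[Si](C(C)C)(C(C)C)C(C)C)c3c2OC(C)(C)C=C3)COC1=C | intermediate
32 | (8R)-8-Ar-3-methoxy-5-methylidene-2-(3-methylbut-2-enyl)-6-oxaspiro[3.5]non-2-en-1-one, spiro carbon unassigned (not isolated) | O=C1C(CC=C(C)C)=C(OC)C12C[C@H](c1ccc(O[Si](C(C)C)(C(C)C)C(C)C)c3c1OC(C)(C)C=C3)COC2=C | intermediate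
33 | 2-{[(5R)-5-Ar-2-methylideneoxan-3-ylidene](methoxy)methyl}-5-methylhexa-1,4-dien-1-one, C6 and C8a cis on the C5=C4a bond (dienylketene, not isolated) | O=C=C(CC=C(C)C)/C(OC)=C1/C[C@H](c2ccc(O[Si](C(C)C)(C(C)C)C(C)C)c3c2OC(C)(C)C=C3)COC1=C | intermediate
34 | (3R)-3-Ar-5-methoxy-6-(3-methylbut-2-enyl)-3,4-dihydro-2H-chromen-7(8H)-one (not isolated) | O=C1CC2=C(C[C@H](c3ccc(O[Si](C(C)C)(C(C)C)C(C)C)c4c3OC(C)(C)C=C4)CO2)C(OC)=C1CC=C(C)C | intermediate
35 | (3R)-3-[2,2-dimethyl-5-(triisopropylsilyloxy)-2H-chromen-8-yl]-5-methoxy-6-(3-methylbut-2-enyl)-3,4-dihydro-2H-chromen-7-ol | COc1c(CC=C(C)C)c(O)cc2c1C[C@H](c1ccc(O[Si](C(C)C)(C(C)C)C(C)C)c3c1OC(C)(C)C=C3)CO2 | intermediate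
36 | (3R)-3-(5-hydroxy-2,2-dimethyl-2H-chromen-8-yl)-5-methoxy-6-(3-methylbut-2-enyl)-3,4-dihydro-2H-chromen-7-ol | COc1c(CC=C(C)C)c(O)cc2c1C[C@H](c1ccc(O)c3c1OC(C)(C)C=C3)CO2 | target

Total step count: 16. Longest linear sequence: 15 (steps 1 to 13, 15 and 16); step 14 is a one-step side branch.

Steps most likely to fail

1. Step 15.
- What may go wrong: the vinylogous-ester stabilisation of 26 may slow the first electrocyclic opening. Thermal decay of 30 and acylation of the newly formed phenol by the ketene could then overtake the productive capture.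
- Fallback: the same vinylketene is made near room temperature by 1,4-dehydrochlorination instead of by ring opening. It sets out from 19.
- Et3SiCl and imidazole should give tert-butyl (4R)-4-Ar-5-(triethylsilyloxy)pentanoate F1.
- Claisen-type C-acylation of its lithium enolate (LiN(iPr)2, 2 equiv, then 1-acetylimidazole, THF, −78 °C) should give tert-butyl (4R)-2-acetyl-4-Ar-5-(triethylsilyloxy)pentanoate F2.
- AcOH–THF–H2O followed by PPTS in warm toluene should remove the silyl group and cyclodehydrate the δ-hydroxy β-keto ester to tert-butyl (3R)-3-Ar-6-methyl-3,4-dihydro-2H-pyran-5-carboxylate F3.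
- TBSOTf and 2,6-lutidine should give tert-butyldimethylsilyl (3R)-3-Ar-6-methyl-3,4-dihydro-2H-pyran-5-carboxylate F4, and (COCl)2 with catalytic DMF should give (3R)-3-Ar-6-methyl-3,4-dihydro-2H-pyran-5-carbonyl chloride F5.
- Triethylamine in toluene in the presence of 30 removes HCl across the C8 methyl group and the acyl chloride. The fallback comes back to the route at vinylketene 31 and, after warming to finish the cascade, at 35.

2. Step 11.
- What may go wrong: amine-promoted dimerisation of the monoalkylketene may outrun its capture by ethoxyacetylene.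
- Fallback: the roles of the partners are exchanged. The chain carries the ynol ether, and the two-carbon unit arrives as dichloroketene, which is made in excess and does not dimerise. It sets out from 19.
- TBSCl and imidazole should give tert-butyl (4R)-4-Ar-5-(tert-butyldimethylsilyloxy)pentanoate F6.
- LiN(iPr)2 and then ClP(O)(OEt)2 should give (4R)-1-tert-butoxy-4-Ar-5-(tert-butyldimethylsilyloxy)pent-1-en-1-yl diethyl phosphate F7.
- t-BuLi (2 equiv, THF, −78 °C) should eliminate phosphate to give tert-butyl{[(2R)-2-Ar-5-tert-butoxypent-4-yn-1-yl]oxy}dimethylsilane F8.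
- Dichloroketene (Cl3CCOCl, Zn–Cu couple, Et2O, rt) should add with the same polarity rule to give 3-tert-butoxy-4,4-dichloro-2-[(2R)-2-Ar-3-(tert-butyldimethylsilyloxy)propyl]cyclobut-2-en-1-one F9.
- Zn, AcOH and TMEDA in EtOH should remove both chlorines to give 3-tert-butoxy-2-[(2R)-2-Ar-3-(tert-butyldimethylsilyloxy)propyl]cyclobut-2-en-1-one F10.
- 1 M HCl in THF cleaves the tert-butyl vinylogous ester and the alkyl silyl ether, and the fallback comes back to the route at 25.

3. Step 13.
- What may go wrong: the activated primary carbinol may be attacked through the other enolate tautomer. It may also be displaced with participation of the electron-rich ring B aryl group (1,2-aryl shift), or couple intermolecularly.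
- Fallback: ring C is closed at the other end, by forming O1–C8a instead of O1–C2. It sets out from 25.
- Acid-catalysed dehydrative etherification of the vinylogous acid by its own primary alcohol (PPTS, toluene, 4 Å molecular sieves, 60 °C) is an addition–elimination at C8a. It keeps C4a sp2 throughout, never activates C2, and loses only water.
- It comes back to the route at 26 and makes no new compound (F0).

Further compounds
F1 | step 15 | tert-butyl (4R)-4-Ar-5-(triethylsilyloxy)pentanoate | CC(C)(C)OC(=O)CC[C@H](c1ccc(O[Si](C(C)C)(C(C)C)C(C)C)c2c1OC(C)(C)C=C2)CO[Si](CC)(CC)CC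
F2 | step 15 | tert-butyl (4R)-2-acetyl-4-Ar-5-(triethylsilyloxy)pentanoate, both epimers at C2 | CC(=O)C(C[C@H](c1ccc(O[Si](C(C)C)(C(C)C)C(C)C)c2c1OC(C)(C)C=C2)CO[Si](CC)(CC)CC)C(=O)OC(C)(C)C
F3 | step 15 | tert-butyl (3R)-3-Ar-6-methyl-3,4-dihydro-2H-pyran-5-carboxylate | CC1=C(C(=O)OC(C)(C)C)C[C@H](c2ccc(O[Si](C(C)C)(C(C)C)C(C)C)c3c2OC(C)(C)C=C3)CO1
F4 | step 15 | tert-butyldimethylsilyl (3R)-3-Ar-6-methyl-3,4-dihydro-2H-pyran-5-carboxylate | CC1=C(C(=O)O[Si](C)(C)C(C)(C)C)C[C@H](c2ccc(O[Si](C(C)C)(C(C)C)C(C)C)c3c2OC(C)(C)C=C3)CO1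
F5 | step 15 | (3R)-3-Ar-6-methyl-3,4-dihydro-2H-pyran-5-carbonyl chloride | CC1=C(C(=O)Cl)C[C@H](c2ccc(O[Si](C(C)C)(C(C)C)C(C)C)c3c2OC(C)(C)C=C3)CO1
F6 | step 11 | tert-butyl (4R)-4-Ar-5-(tert-butyldimethylsilyloxy)pentanoate | CC(C)(C)OC(=O)CC[C@H](c1ccc(O[Si](C(C)C)(C(C)C)C(C)C)c2c1OC(C)(C)C=C2)CO[Si](C)(C)C(C)(C)C
F7 | step 11 | (4R)-1-tert-butoxy-4-Ar-5-(tert-butyldimethylsilyloxy)pent-1-en-1-yl diethyl phosphate | CCOP(=O)(OCC)OC(OC(C)(C)C)=CC[C@H](c1ccc(O[Si](C(C)C)(C(C)C)C(C)C)c2c1OC(C)(C)C=C2)CO[Si](C)(C)C(C)(C)C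
F8 | step 11 | tert-butyl{[(2R)-2-Ar-5-tert-butoxypent-4-yn-1-yl]oxy}dimethylsilane | CC(C)(C)OC#CC[C@H](c1ccc(O[Si](C(C)C)(C(C)C)C(C)C)c2c1OC(C)(C)C=C2)CO[Si](C)(C)C(C)(C)C
F9 | step 11 | 3-tert-butoxy-4,4-dichloro-2-[(2R)-2-Ar-3-(tert-butyldimethylsilyloxy)propyl]cyclobut-2-en-1-one | CC(C)(C)OC1=C(C[C@H](c2ccc(O[Si](C(C)C)(C(C)C)C(C)C)c3c2OC(C)(C)C=C3)CO[Si](C)(C)C(C)(C)C)C(=O)C1(Cl)Cl
F10 | step 11 | 3-tert-butoxy-2-[(2R)-2-Ar-3-(tert-butyldimethylsilyloxy)propyl]cyclobut-2-en-1-one | CC(C)(C)OC1=C(C[C@H](c2ccc(O[Si](C(C)C)(C(C)C)C(C)C)c3c2OC(C)(C)C=C3)CO[Si](C)(C)C(C)(C)C)C(=O)C1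
F0 | step 13 | none | none
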